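## Retrosynthetic overview

1. Feature: the ten-membered carbocycle is read as the rim of a decalin whose fusion atoms are the two oxygen-bearing carbons C3 and C8 (1,6 across the ring). Ring A = C3–C4–C5–C6–C7–C8 is the carvone ring (C15 methyl, Z-C4=C5, C7 arm), ring B = C3–C2–C1–C10–C9–C8, and the C10 carbinol, 1,4 to C3, is tied to C3 as a C3–O–C10 ether.
2. Endgame disconnections: C3–OH (CBS reduction of the enone), C8 tiglate (esterification), C8–OH (1,3-anti reduction steered by the C10 hydroxyl), ketal acetate at C3.
3. Key disconnection: the C3–C8 bond, re-formed on paper to give a 3,10-oxa-bridged decalin-8-ol; in the forward direction, alkoxy-radical β-scission of that bond releases the cyclodecenone.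
4. Ring order: ring A bought as (R)-carvone; cis-γ-lactone closed on C6 by iodolactonisation; ring B by ring-closing metathesis (C1=C10) of an allyl on C3 and a methallyl on C8; oxolane bridge by iodoetherification; ten-membered ring last, by scission.

Key step: step 17

Remark on numbering: atoms carry the germacrane numbers of the target (C1–C15) in every intermediate; names built on "carvone" use carvone numbering.

Assumption: the 10-hydroxy-3-ketones 26 and 29 are written as open hydroxy enones; at rest they are expected to sit largely as their 3,10-hemiketals (as drawn for 25) and to react through the tautomer that the step requires.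

## Route

Step 1
Reactants: 1 (R)-carvone
Product: 2 (R)-10-chlorocarvone, (5R)-5-(3-chloroprop-1-en-2-yl)-2-methylcyclohex-2-en-1-one
Conditions: Ca(OCl)2, CO2 (dry ice), CH2Cl2–H2O, 0 °C
Reagents that add atoms: calcium hypochlorite, [Ca+2].[O-]Cl.[O-]Cl
Why: Ene-type allylic chlorination by HOCl released in situ attacks only the electron-rich isopropenyl group (the enone is too electron-poor) and, through the allylic shift, gives the 2-substituted allyl chloride that becomes C12, without touching the C7 stereocentre.

Step 2
Reactants: 2 (R)-10-chlorocarvone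
Product: 3 (R)-10-acetoxycarvone
Conditions: KOAc, Bu4NI (cat.), DMF, 50 °C
Reagents that add atoms: potassium acetate, CC(=O)[O-].[K+]
Why: SN2 displacement of the primary allylic chloride by acetate (iodide catalysis) installs the C12 oxygen without exposing the enone to hydroxide.

Step 3
Reactants: 3 (R)-10-acetoxycarvone
Product: 4 (R)-10-hydroxycarvone
Conditions: K2CO3 (cat.), MeOH, 0 °C
Reagents that add atoms: none
Why: Base-catalysed transesterification with methanol frees the primary allylic alcohol under conditions too mild for conjugate addition to the enone.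

Step 4
Reactants: 4 (R)-10-hydroxycarvone
Product: 5 (R)-10-(tert-butyldimethylsilyloxy)carvone
Conditions: TBSCl, imidazole, DMF, 25 °C
Reagents that add atoms: tert-butyldimethylsilyl chloride, CC(C)(C)[Si](C)(C)Cl
Why: Standard silylation of a primary alcohol masks C12–OH against the two enolate steps that follow.

Step 5
Reactants: 5 (R)-10-(tert-butyldimethylsilyloxy)carvone; 6 methallyl bromide
Product: 8 (5R,6S)-6-methallyl-10-(tert-butyldimethylsilyloxy)carvone (methallyl trans to the C5 arm), via lithium enolate 7 (not isolated)
Conditions: LiN(iPr)2, THF, −78 °C; then 6, DMPU, −78 → −20 °C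
Reagents that add atoms: none
Why: Kinetic deprotonation at the α′ carbon (C8) gives the cross-conjugated enolate, which is alkylated anti to the neighbouring C7 arm (enolate alkylation) and forms the C8–C9 bond; the C8 configuration is provisional because the centre is enolised again in step 6.

Step 6
Reactants: 8 (5R,6S)-6-methallyl-10-(tert-butyldimethylsilyloxy)carvone
Product: 10 (5S,6S)-6-hydroxy-6-methallyl-10-(tert-butyldimethylsilyloxy)carvone (hydroxyl trans to the C5 arm), via potassium enolate 9 (not isolated)
Conditions: KN(SiMe3)2, THF, −78 °C; then trans-2-(phenylsulfonyl)-3-phenyloxaziridine, −78 °C; aq. NH4Cl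
Reagents that add atoms: trans-2-(phenylsulfonyl)-3-phenyloxaziridine, O=S(=O)(N1OC1c1ccccc1)c1ccccc1
Why: Removal of the remaining tertiary α′ hydrogen gives the tetrasubstituted enolate, and the Davis oxaziridine transfers oxygen to the face opposite the C7 arm (held pseudo-axial by allylic strain with the C8 substituent), so the new C8 hydroxyl is trans and the methallyl group cis to the arm (enolate hydroxylation).

Step 7
Reactants: 10 (5S,6S)-6-hydroxy-6-methallyl-10-(tert-butyldimethylsilyloxy)carvone
Product: 11 (5S,6S)-6,10-dihydroxy-6-methallylcarvone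
Conditions: HF·pyridine, THF–pyridine, 0 → 25 °C
Reagents that add atoms: none
Why: Fluoride cleavage of the silyl ether under buffered, non-basic conditions frees the primary allylic alcohol without risking an α-ketol shift of the tertiary hydroxy ketone.

Step 8
Reactants: 11 (5S,6S)-6,10-dihydroxy-6-methallylcarvone
Product: 12 2-[(1S,2S)-2-hydroxy-4-methyl-2-(2-methylprop-2-en-1-yl)-3-oxocyclohex-4-en-1-yl]prop-2-enal
Conditions: MnO2, CH2Cl2, 25 °C
Reagents that add atoms: none
Why: MnO2 oxidises only the allylic primary alcohol to the 2-substituted acrolein and leaves the tertiary C8 alcohol alone (allylic oxidation).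

Step 9
Reactants: 12 the enal of step 8
Product: 13 2-[(1S,2S)-2-hydroxy-4-methyl-2-(2-methylprop-2-en-1-yl)-3-oxocyclohex-4-en-1-yl]prop-2-enoic acid
Conditions: NaClO2, NaH2PO4, 2-methyl-2-butene, t-BuOH–H2O, 0 → 25 °C
Reagents that add atoms: sodium chlorite, [Na+].[O-]Cl=O
Why: Pinnick oxidation converts the enal into the acrylic acid (C12) under buffered conditions, the scavenger removing HOCl so that the methallyl alkene is not chlorinated.

Step 10
Reactants: 13 the acrylic acid of step 9
Product: 15 2-[(1S,6S)-6-hydroxy-4-methyl-6-(2-methylprop-2-en-1-yl)-5-oxocyclohex-2-en-1-yl]prop-2-enoic acid (β,γ-enone; C4 epimers), via tripotassium dienolate 14 (not isolated)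
Conditions: KN(SiMe3)2 (3.5 equiv), THF, −78 → −40 °C; then AcOH, THF, −78 °C (inverse quench)
Reagents that add atoms: none
Why: With C8 quaternary the only enolisable position is the γ-carbon C6, so excess amide (which also deprotonates the acid and the alcohol) gives the through-conjugated dienolate, and kinetic protonation at the α-carbon C4 moves the alkene to C5=C6 (deconjugative protonation of an extended enolate); the C4 centre forms as a mixture and is erased in step 12.

Step 11
Reactants: 15 the β,γ-enone acid of step 10
Product: 16 iodolactone, 4-hydroxy-7-iodo-6-methyl-3-methylidene-4-(2-methylprop-2-en-1-yl)hexahydro-1-benzofuran-2,5-dione (cis-fused; C5 iodine trans to the C6 lactone oxygen; C4 epimers)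
Conditions: I2, NaHCO3, MeCN–H2O, 0 °C, dark
Reagents that add atoms: iodine, II
Why: Iodolactonisation: the tethered carboxylate can reach C6 only on the face of the C7 arm, so 5-exo attack on the iodonium ion formed on the opposite face closes the cis-fused γ-lactone (C6–O syn to C7–C11) and places iodine at C5 anti to the new C–O bond, while bicarbonate at 0 °C is too weak to reconjugate the ketone first.

Step 12
Reactants: 16 iodolactone
Product: 17 (3aR,4S,7aR)-4-hydroxy-6-methyl-3-methylidene-4-(2-methylprop-2-en-1-yl)-3a,7a-dihydro-1-benzofuran-2,5(3H,4H)-dione (ring A keto-lactone; 6R,7R,8S in target numbering)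
Conditions: DBU, CH2Cl2, 0 °C
Reagents that add atoms: none
Why: E1cB dehydroiodination of the β-iodo ketone (C4–H is α to the carbonyl, iodide on C5 is β) restores the C4=C5 enone inside ring A, with C3 and C6 necessarily cis on the alkene, and removes the stray C4 centre.

Step 13
Reactants: 17 ring A keto-lactone; 18 allyl bromide
Product: 20 (3aR,4S,5S,7aR)-4,5-dihydroxy-6-methyl-3-methylidene-4-(2-methylprop-2-en-1-yl)-5-(prop-2-en-1-yl)-3a,4,5,7a-tetrahydro-1-benzofuran-2(3H)-one (trans-3,8-diol in target numbering), via allylindium sesquibromide 19 (not isolated)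
Conditions: In powder, 18, THF–H2O, 25 °C
Reagents that add atoms: none
Why: Barbier allylation with indium: the allylindium reagent adds 1,2 to the ketone chelated to the free C8 hydroxyl and attacks the face opposite the axial methallyl group and the lactone, so the allyl group ends anti to methallyl and the new C3 hydroxyl trans to the C8 hydroxyl, while the lactone, the acrylate and the enone β-carbon are left alone.

Step 14
Reactants: 20 trans-3,8-diol diene
Product: 21 (3S,6R,7R,8S)-3,8-dihydroxy-3,8-cyclogermacra-1(10),4,11(13)-trien-12,6-olide (trans-fused decalin diol)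
Conditions: second-generation Grubbs catalyst RuCl2(=CHPh)(PCy3)(H2IMes) (5 mol %), CH2Cl2, 40 °C
Reagents that add atoms: none
Why: Ring-closing metathesis joins the allyl and methallyl groups (trans on C3 and C8, diequatorial after ring flip) into ring B with the trisubstituted C1=C10 alkene and loss of ethene, the electron-poor α-methylene lactone and the hindered C4=C5 alkene being poor metathesis partners.

Step 15
Reactants: 21 trans-fused decalin diol
Product: 22 1-iodo-3,10-epoxy-8-hydroxy-3,8-cyclogermacra-4,11(13)-dien-12,6-olide (iodine at C1 anti to the ether oxygen)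
Conditions: I2, NaHCO3, MeCN, 0 °C, dark
Reagents that add atoms: iodine, II
Why: Transannular iodoetherification in the manner of the terpinen-4-ol to 1,4-cineole cyclisation: the axial C3 hydroxyl attacks the tertiary end C10 (Markovnikov) of the iodonium ion formed on the opposite face of C1=C10, which closes the C3–O–C10 oxolane bridge (a 7-oxanorbornane) and fixes C10 with its oxygen on the face of the C3 oxygen.

Step 16
Reactants: 22 iodo ether
Product: 23 (3S,6R,7R,8S,10S)-3,10-epoxy-8-hydroxy-3,8-cyclogermacra-4,11(13)-dien-12,6-olide (3,10-oxa-bridged decalin-8-ol)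
Conditions: Bu3SnH, Et3B (cat.), air, toluene, −20 → 0 °C
Reagents that add atoms: none
Why: Radical deiodination: with low-temperature Et3B/air initiation the stannyl radical abstracts iodine far faster than it adds to the α-methylene lactone, and the secondary C1 radical is quenched by excess Bu3SnH before it can add to the acrylate, so only the C1 centre is erased.

Step 17
Reactants: 23 3,10-oxa-bridged decalin-8-ol
Product: 24 (3S,6R,7R,10S)-3-acetoxy-3,10-epoxy-8-oxogermacra-4Z,11(13)-dien-12,6-olide (acetoxy group cis to the C14 methyl across the oxolane)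
Conditions: PhI(OAc)2, I2, CH2Cl2, visible light, 20 °C
Reagents that add atoms: (diacetoxyiodo)benzene, CC(=O)OI(OC(C)=O)c1ccccc1
Why: Acetyl hypoiodite, formed from PhI(OAc)2 and I2, should turn the tertiary C8 alcohol into its hypoiodite; light breaks the O–I bond and the C8 alkoxy radical fragments by β-scission of the ring-fusion bond C8–C3, leaving C8 as a ketone and C3 as a tertiary radical that is allylic to C4=C5 and α to the bridging oxygen, which is then oxidised (iodine-atom transfer and ionisation) to the bridged oxocarbenium ion and capped by acetate. The closest known reaction type is the hypoiodite (Suárez-type) β-fragmentation of fused bicyclic carbinols and of carbinols next to an ether carbon, where the α-oxygenated carbon radical likewise ends as an acetoxy acetal. No new ring is made: removing the bond that rings A and B share merges their outer atoms into the cyclodec-4-en-8-one, and the oxolane O–C3–C2–C1–C10 stays behind as a 1,4-bridge that keeps C10 locked. The one new stereocentre, the ketal carbon C3, is dictated by the bicycle, because acetate can reach the oxocarbenium ion only on the face turned away from the C4–C9 chain, which puts the acetoxy group cis to the C14 methyl; the Z geometry of C4=C5 is inherited from ring A, and C6, C7 and C10 are not touched. The step needs cleavage of C8–C3 rather than C8–C7 or C8–C9, and the substrate secures this through the oxygen lone pair and the C4=C5 π bond that stabilise the C3 radical and through release of the 7-oxanorbornane strain, whereas the alternatives would give only a secondary allylic radical at C7 or a primary one at C9 and keep the strained bicycle. A short reaction time at 20 °C or below and a bicarbonate/thiosulfate quench should keep the C11=C13 alkene from drifting into conjugation with the new C8 ketone.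

Step 18
Reactants: 24 ketal acetate
Product: 26 (6R,7S,8R,10S)-8,10-dihydroxy-3-oxogermacra-4Z,11(13)-dien-12,6-olide (drawn open), via hemiketal 25 (not isolated)
Conditions: AcOH–H2O–MeCN, 0 °C; toluene azeotrope; then Me4NBH(OAc)3, MeCN–AcOH, −30 → −20 °C
Reagents that add atoms: water, O
Why: Aqueous acetic acid ionises the tertiary, allylically stabilised ketal acetate and water gives the hemiketal, whose open 10-hydroxy-3,8-dione tautomer binds the triacetoxyborohydride through the tertiary C10 hydroxyl and receives hydride intramolecularly at the β-carbonyl C8 (Evans–Saksena directed reduction), setting C8 1,3-anti to C10, that is (8R); the C3 carbonyl (conjugated, largely masked as hemiketal and only γ to the directing hydroxyl) and the acrylate are not reduced.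

Step 19
Reactants: 26 8,10-dihydroxy-3-ketone; 27 tiglic acid
Product: 29 (6R,7S,8R,10S)-10-hydroxy-3-oxo-8-tigloyloxygermacra-4Z,11(13)-dien-12,6-olide (drawn open), via mixed anhydride 28 (not isolated)
Conditions: 27, 2,4,6-trichlorobenzoyl chloride, Et3N, toluene, 25 °C; then 26, 4-(dimethylamino)pyridine, toluene, 25 °C
Reagents that add atoms: none
Why: Yamaguchi esterification: tiglic acid is activated as the mixed anhydride and transferred to the only secondary hydroxyl (C8), the tertiary C10 or hemiketal hydroxyl being too hindered to acylate, and the E geometry of the tiglate is kept.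

Step 20
Reactants: 29 8-O-tigloyl 3-enone
Product: 30 (3S,6R,7S,8R,10S)-3,10-dihydroxy-8-tigloyloxygermacra-4Z,11(13)-dien-12,6-olide (CNP0137971.1)
Conditions: (R)-2-methyl-CBS-oxazaborolidine [(3aR)-1-methyl-3,3-diphenyltetrahydro-1H,3H-pyrrolo[1,2-c][1,3,2]oxazaborole] (1 equiv), catecholborane (3 equiv), toluene–CH2Cl2, −78 → −40 °C; then MeOH, aq. NaHCO3
Reagents that add atoms: none
Why: Corey–Bakshi–Shibata reduction: the ketone is supplied by the ring–chain equilibrium of the hemiketal, and the (R)-oxazaborolidine–catecholborane complex treats the α-methylvinyl side (C4) as the large group and delivers hydride 1,2 to give the (3S)-allylic alcohol under reagent control, leaving the tiglate, the lactone and both conjugated alkenes untouched.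

## Compound list

1 | (R)-carvone | CC1=CC[C@H](CC1=O)C(C)=C | starting material
2 | (R)-10-chlorocarvone | O=C1C(C)=CC[C@@H](C(=C)CCl)C1 | intermediate
3 | (R)-10-acetoxycarvone | O=C1C(C)=CC[C@@H](C(=C)COC(C)=O)C1 | intermediate
4 | (R)-10-hydroxycarvone | O=C1C(C)=CC[C@@H](C(=C)CO)C1 | intermediate
5 | (R)-10-(tert-butyldimethylsilyloxy)carvone | O=C1C(C)=CC[C@@H](C(=C)CO[Si](C)(C)C(C)(C)C)C1 | intermediate
6 | methallyl bromide (3-bromo-2-methylprop-1-ene) | C=C(C)CBr | starting material
7 | lithium cross-conjugated enolate of 5 | C=C(CO[Si](C)(C)C(C)(C)C)[C@@H]1CC=C(C)C(O[Li])=C1 | intermediate (not isolated)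
8 | (5R,6S)-6-methallyl-10-(tert-butyldimethylsilyloxy)carvone | O=C1C(C)=CC[C@@H](C(=C)CO[Si](C)(C)C(C)(C)C)[C@@H]1CC(C)=C | intermediate
9 | potassium enolate of 8 | C=C(CO[Si](C)(C)C(C)(C)C)[C@@H]1CC=C(C)C(O[K])=C1CC(C)=C | intermediate (not isolated)
10 | (5S,6S)-6-hydroxy-6-methallyl-10-(tert-butyldimethylsilyloxy)carvone | O=C1C(C)=CC[C@@H](C(=C)CO[Si](C)(C)C(C)(C)C)[C@@]1(O)CC(C)=C | intermediate
11 | (5S,6S)-6,10-dihydroxy-6-methallylcarvone | O=C1C(C)=CC[C@@H](C(=C)CO)[C@@]1(O)CC(C)=C | intermediate
12 | 2-[(1S,2S)-2-hydroxy-4-methyl-2-(2-methylprop-2-en-1-yl)-3-oxocyclohex-4-en-1-yl]prop-2-enal | O=C1C(C)=CC[C@@H](C(=C)C=O)[C@@]1(O)CC(C)=C | intermediate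
13 | 2-[(1S,2S)-2-hydroxy-4-methyl-2-(2-methylprop-2-en-1-yl)-3-oxocyclohex-4-en-1-yl]prop-2-enoic acid | O=C1C(C)=CC[C@@H](C(=C)C(=O)O)[C@@]1(O)CC(C)=C | intermediate
14 | tripotassium carboxylate–alkoxide–dienolate of 13 | [K]OC(=O)C(=C)[C@@H]1C=CC(C)=C(O[K])[C@]1(O[K])CC(C)=C | intermediate (not isolated)
15 | 2-[(1S,6S)-6-hydroxy-4-methyl-6-(2-methylprop-2-en-1-yl)-5-oxocyclohex-2-en-1-yl]prop-2-enoic acid (C4 epimers) | O=C1C(C)C=C[C@@H](C(=C)C(=O)O)[C@@]1(O)CC(C)=C | intermediate
16 | iodolactone (cis-fused, C5–I trans to C6–O, C4 epimers) | O=C1C(C)[C@H](I)[C@H]2OC(=O)C(=C)[C@H]2[C@@]1(O)CC(C)=C | intermediate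
17 | (3aR,4S,7aR)-4-hydroxy-6-methyl-3-methylidene-4-(2-methylprop-2-en-1-yl)-3a,7a-dihydro-1-benzofuran-2,5(3H,4H)-dione | O=C1C(C)=C[C@H]2OC(=O)C(=C)[C@H]2[C@@]1(O)CC(C)=C | intermediate
18 | allyl bromide | C=CCBr | starting material
19 | allylindium sesquibromide (trivalent indium) | C=CC[In](Br)Br.C=CC[In](Br)CC=C | intermediate (not isolated)
20 | (3aR,4S,5S,7aR)-4,5-dihydroxy-6-methyl-3-methylidene-4-(2-methylprop-2-en-1-yl)-5-(prop-2-en-1-yl)-3a,4,5,7a-tetrahydro-1-benzofuran-2(3H)-one | O[C@@]1(CC=C)C(C)=C[C@H]2OC(=O)C(=C)[C@H]2[C@@]1(O)CC(C)=C | intermediate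
21 | (3S,6R,7R,8S)-3,8-dihydroxy-3,8-cyclogermacra-1(10),4,11(13)-trien-12,6-olide | O[C@]12CC=C(C)C[C@]1(O)[C@@H]1C(=C)C(=O)O[C@@H]1C=C2C | intermediate
22 | 1-iodo-3,10-epoxy-8-hydroxy-3,8-cyclogermacra-4,11(13)-dien-12,6-olide (I anti to ether O) | C[C@@]12[C@H](I)C[C@]3(O1)C(C)=C[C@H]1OC(=O)C(=C)[C@H]1[C@@]3(O)C2 | intermediate
23 | (3S,6R,7R,8S,10S)-3,10-epoxy-8-hydroxy-3,8-cyclogermacra-4,11(13)-dien-12,6-olide | C[C@@]12CC[C@]3(O1)C(C)=C[C@H]1OC(=O)C(=C)[C@H]1[C@@]3(O)C2 | intermediate
24 | (3S,6R,7R,10S)-3-acetoxy-3,10-epoxy-8-oxogermacra-4Z,11(13)-dien-12,6-olide | C[C@@]12CC[C@](O1)(OC(C)=O)/C(C)=C\[C@H]1OC(=O)C(=C)[C@H]1C(=O)C2 | intermediate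
25 | (3R,6R,7R,10S)-3-hydroxy-3,10-epoxy-8-oxogermacra-4Z,11(13)-dien-12,6-olide (hemiketal) | C[C@@]12CC[C@](O1)(O)/C(C)=C\[C@H]1OC(=O)C(=C)[C@H]1C(=O)C2 | intermediate (not isolated)
26 | (6R,7S,8R,10S)-8,10-dihydroxy-3-oxogermacra-4Z,11(13)-dien-12,6-olide | C=C1C(=O)O[C@@H]2/C=C(/C)C(=O)CC[C@](C)(O)C[C@@H](O)[C@H]12 | intermediate
27 | tiglic acid | C/C=C(\C)C(=O)O | starting material
28 | tiglic 2,4,6-trichlorobenzoic anhydride | C/C=C(\C)C(=O)OC(=O)c1c(Cl)cc(Cl)cc1Cl | intermediate (not isolated)
29 | (6R,7S,8R,10S)-10-hydroxy-3-oxo-8-tigloyloxygermacra-4Z,11(13)-dien-12,6-olide | C=C1C(=O)O[C@@H]2/C=C(/C)C(=O)CC[C@](C)(O)C[C@@H](OC(=O)/C(C)=C/C)[C@H]12 | intermediate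
30 | (3S,6R,7S,8R,10S)-3,10-dihydroxy-8-tigloyloxygermacra-4Z,11(13)-dien-12,6-olide (CNP0137971.1) | C=C1C(=O)O[C@@H]2/C=C(/C)[C@@H](O)CC[C@](C)(O)C[C@@H](OC(=O)/C(C)=C/C)[C@H]12 | target

## Step count and risks

Total step count: 20. Longest linear sequence: 20 steps, from (R)-carvone (1).

**Step 17 (scission).** What may go wrong: acetyl hypoiodite may add across C4=C5, the C8 alkoxy radical may abstract a hydrogen from the C14 or C15 methyl instead of fragmenting, or the C11=C13 alkene may move into conjugation with the new ketone. The fallback cuts the same C3–C8 bond by a two-electron path before the bridge is built. It sets out from diol 21: Criegee glycol cleavage with Pb(OAc)4 in benzene–pyridine should give the ring-opened (1(10)Z,4Z)-3,8-dioxogermacra-1(10),4,11(13)-trien-12,6-olide F1 without light or electrophilic iodine. N-Iodosuccinimide in MeOH–CH2Cl2 then closes the bridge by transannular iodoketalisation (the C3 carbonyl oxygen attacks the tertiary C10 of the iodonium ion and methanol caps the oxocarbenium ion) to give the 1-iodo-3-methoxy-3,10-epoxy ketone F2. Bu3SnH/Et3B removes the iodine to give the methyl ketal F3, which is hydrolysed and reduced under the conditions of step 18 in place of 24 and so returns to the route at 26. The price is that C10 is then set in the flexible ten-membered ring instead of the rigid decalin, so its configuration would have to be proved.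

**Step 10 (deconjugation).** What may go wrong: γ-deprotonation of the already doubly charged substrate may be incomplete, the tertiary α-hydroxy ketone may undergo a base-induced ketol shift, or the β,γ-enone may reconjugate before the lactone is closed. The fallback avoids the deconjugated ketone and the iodolactonisation. It sets out from acid 13: excess Me3SiOTf/Et3N (CH2Cl2, 0 °C) should give the tris(trimethylsilyl) derivative F4 (silyl ester, C8 silyl ether and 3-silyloxy-3,5-diene, γ-enolisation being the only one open). N-Bromosuccinimide (THF, −78 °C) then brominates the γ-carbon C6 anti to the C7 arm to give the 6-bromo enone F5. Bu4NF (THF, 0 °C) frees the carboxylate, which displaces the allylic bromide with inversion to the cis-lactone, and removes the C8 silyl ether, returning to the route at 17.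

**Step 20 (C3 reduction).** What may go wrong: under aprotic conditions the ketone may stay locked in the closed hemiketal, borane may be consumed by the tertiary hydroxyl, or the conformation of the ten-membered ring may override reagent control of the facial selectivity. The fallback moves the reduction into a protic medium where ring and chain forms exchange freely and puts it under enzyme control. It sets out from 29: an (S)-selective ketoreductase chosen from a panel, with NADPH recycled by glucose/glucose dehydrogenase in pH 7 buffer–DMSO at 30 °C, would give 30 directly; no new compound is made (F0).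

## Further compounds

F1 | step 17 | (1(10)Z,4Z)-3,8-dioxogermacra-1(10),4,11(13)-trien-12,6-olide | O=C1C/C=C(C)\CC(=O)[C@@H]2C(=C)C(=O)O[C@@H]2/C=C\1C
F2 | step 17 | 1-iodo-3-methoxy-3,10-epoxy-8-oxogermacra-4Z,11(13)-dien-12,6-olide | C[C@@]12[C@H](I)C[C@](O1)(OC)/C(C)=C\[C@H]1OC(=O)C(=C)[C@H]1C(=O)C2
F3 | step 17 | 3-methoxy-3,10-epoxy-8-oxogermacra-4Z,11(13)-dien-12,6-olide | C[C@@]12CC[C@](O1)(OC)/C(C)=C\[C@H]1OC(=O)C(=C)[C@H]1C(=O)C2
F4 | step 10 | trimethylsilyl ester, C8 trimethylsilyl ether and 3-trimethylsilyloxy-3,5-diene of 13 | C=C(C(=O)O[Si](C)(C)C)[C@@H]1C=CC(C)=C(O[Si](C)(C)C)[C@]1(O[Si](C)(C)C)CC(C)=C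
F5 | step 10 | 6-bromo enone (Br trans to the C7 arm), silyl ester and C8 silyl ether retained | O=C1C(C)=C[C@H](Br)[C@@H](C(=C)C(=O)O[Si](C)(C)C)[C@@]1(O[Si](C)(C)C)CC(C)=C
F0 | step 20 | none | none
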